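**Retrosynthetic overview**
1. Target ⇒ its ring B tri-O-methyl ether; the last step is ether cleavage only.
2. Key disconnection: the pyranone O1–C2 bond. C2 is passed from a lactone oxygen (an isocoumarin built on ring B) to the ortho phenol oxygen of ring A, and the same event releases the CO2H group.
3. The isocoumarin ketone ⇒ 5-heptylresorcinol + (isocoumarin-3-yl)acetic acid. Friedel–Crafts C-acylation fixes the 5-heptyl/7-hydroxy pattern.
4. That acid ⇒ 2,4,5-trimethoxybenzoic acid + methyl (E)-4-chloro-3-methoxybut-2-enoate, by C6 metalation and allyl coupling.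
5. Ring order: both benzene rings are bought. The isocoumarin lactone ring is closed first as a temporary ring. The chromone pyranone ring is closed second, in the event that opens the lactone.

Assumption: the target SMILES contains no stereocentre and no stereogenic double bond, so the compound is achiral and needs no stereocontrol.

**Step 1**
Reactants: 1 2,4,5-trimethoxybenzoic acid; 2 methyl (E)-4-chloro-3-methoxybut-2-enoate
Product: 6 6-[(E)-3-carboxy-2-methoxyprop-2-enyl]-2,4,5-trimethoxybenzoic acid, via dilithio benzoate 3 (not isolated), via arylzinc chloride 4 (not isolated), via ester carboxylate 5 (not isolated)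
Conditions: s-BuLi (2.2 equiv), TMEDA, THF, –78 °C; ZnCl2, –78 to 0 °C; 2, Pd(OAc)2 (3 mol%), SPhos (6 mol%), rt; then aq LiOH, 50 °C; HCl to pH 2, 0 °C
Reagents that add atoms: lithium hydroxide, [Li+].[OH-]
Why: Directed ortho-metalation of the lithium carboxylate goes to C6, the only position ortho to the carboxylate and also flanked by the 5-OMe group; the arylzinc then undergoes Negishi allyl coupling through a π-allyl complex of divalent palladium at the unhindered CH2 terminus, which keeps the conjugated β-methoxyacrylate (as in known couplings of 4-halocrotonates with aryl metals), and saponification cleaves only the acrylate ester because the base-stable enol ether keeps the latent β-keto acid from losing CO2; no stereocentre is formed.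

**Step 2**
Reactants: 6 6-[(E)-3-carboxy-2-methoxyprop-2-enyl]-2,4,5-trimethoxybenzoic acid; 7 5-heptylbenzene-1,3-diol
Product: 9 3-[2-(2,4-dihydroxy-6-heptylphenyl)-2-oxoethyl]-5,6,8-trimethoxy-1H-isochromen-1-one, via isocoumarinylacetic acid 8 (not isolated)
Conditions: TFA, CH2Cl2, rt, evaporate; 7 (1.3 equiv), BF3·OEt2 (solvent), 70 °C; aq NaOAc
Reagents that add atoms: none
Why: TFA drives an intramolecular addition–elimination of the aryl carboxylic acid on the β-methoxyacrylic acid (loss of MeOH) to give the isocoumarin, which masks the β-keto acid against decarboxylation and Pechmann condensation, and the Nencki-type Friedel–Crafts acylation of 5-alkylresorcinols by arylacetic-type acids in BF3·OEt2 is known to go next to the alkyl chain, ortho to one OH and para to the other; no stereocentre is formed.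

**Step 3**
Reactants: 9 3-[2-(2,4-dihydroxy-6-heptylphenyl)-2-oxoethyl]-5,6,8-trimethoxy-1H-isochromen-1-one
Product: 11 2-[(5-heptyl-7-hydroxy-4-oxo-4H-chromen-2-yl)methyl]-3,4,6-trimethoxybenzoic acid, via spiroketal lactone 10 (not isolated)
Conditions: DBU (3 equiv), MeCN (no alcohol, no water), Ar, 40 °C; cold 0.5 M HCl
Reagents that add atoms: none
Why: Proposed new method: the base shuttles protons between the doubly activated CH2 and C4 so that 9 equilibrates with its exocyclic β-acyloxy enone tautomer, whose β-carbon (isocoumarin C3, the future C2) is attacked 6-endo-trig by the ortho phenoxide of ring A to give the racemic, short-lived spiroketal 10; E1cB loss of the much better leaving aryl carboxylate (pKa about 4 against about 8 for the phenol) then forms the O1–C2 bond, opens the lactone and releases the acid irreversibly as its DBU salt, while the planar lactone holds the enolate carbon away from C1 so that no naphthol can form; the closest known reaction types are the addition–elimination ring closure of 2-hydroxyaryl β-amino or β-alkoxy enones to chromones and the amine-induced isocoumarin-to-isoquinolone exchange.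

**Step 4**
Reactants: 11 2-[(5-heptyl-7-hydroxy-4-oxo-4H-chromen-2-yl)methyl]-3,4,6-trimethoxybenzoic acid
Product: 12 2-[(5-heptyl-7-hydroxy-4-oxo-4H-chromen-2-yl)methyl]-3,4,6-trihydroxybenzoic acid
Conditions: BBr3 (10 equiv), CH2Cl2, –78 °C to rt; ice-water, Ar, no base in the work-up
Reagents that add atoms: none
Why: BBr3 cleavage of aryl methyl ethers (Lewis acid complexation, then bromide SN2 at methyl) removes the three ring B methyl groups while chromone, heptyl chain and acid are untouched, and a cold, air-free, base-free work-up avoids loss of CO2 from the resorcylic-type acid, quinone formation and attack of the new 3-OH on C2; no stereocentre is involved.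

**Compound list**
1 | 2,4,5-trimethoxybenzoic acid | COc1cc(OC)c(C(=O)O)cc1OC | starting material
2 | methyl (E)-4-chloro-3-methoxybut-2-enoate | COC(=O)/C=C(/OC)CCl | starting material
3 | lithium 6-lithio-2,4,5-trimethoxybenzoate | [Li]c1c(OC)c(OC)cc(OC)c1C(=O)[O-].[Li+] | intermediate
4 | lithium 6-(chlorozincio)-2,4,5-trimethoxybenzoate | Cl[Zn]c1c(OC)c(OC)cc(OC)c1C(=O)[O-].[Li+] | intermediate
5 | lithium 6-[(E)-2,4-dimethoxy-4-oxobut-2-enyl]-2,4,5-trimethoxybenzoate | COC(=O)/C=C(/OC)Cc1c(OC)c(OC)cc(OC)c1C(=O)[O-].[Li+] | intermediate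
6 | 6-[(E)-3-carboxy-2-methoxyprop-2-enyl]-2,4,5-trimethoxybenzoic acid | OC(=O)/C=C(/OC)Cc1c(OC)c(OC)cc(OC)c1C(=O)O | intermediate
7 | 5-heptylbenzene-1,3-diol | CCCCCCCc1cc(O)cc(O)c1 | starting material
8 | 2-(5,6,8-trimethoxy-1-oxo-1H-isochromen-3-yl)acetic acid | OC(=O)CC1=Cc2c(OC)c(OC)cc(OC)c2C(=O)O1 | intermediate
9 | 3-[2-(2,4-dihydroxy-6-heptylphenyl)-2-oxoethyl]-5,6,8-trimethoxy-1H-isochromen-1-one | CCCCCCCc1cc(O)cc(O)c1C(=O)CC1=Cc2c(OC)c(OC)cc(OC)c2C(=O)O1 | intermediate
10 | 5-heptyl-7-hydroxy-5',6',8'-trimethoxyspiro[chromane-2,3'-isochromane]-1',4-dione (racemic, short-lived) | CCCCCCCc1cc(O)cc2OC3(CC(=O)c12)Cc1c(OC)c(OC)cc(OC)c1C(=O)O3 | intermediate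
11 | 2-[(5-heptyl-7-hydroxy-4-oxo-4H-chromen-2-yl)methyl]-3,4,6-trimethoxybenzoic acid | CCCCCCCc1cc(O)cc2oc(Cc3c(OC)c(OC)cc(OC)c3C(=O)O)cc(=O)c12 | intermediate
12 | 2-[(5-heptyl-7-hydroxy-4-oxo-4H-chromen-2-yl)methyl]-3,4,6-trihydroxybenzoic acid | CCCCCCCc1cc(O)cc2oc(Cc3c(O)c(O)cc(O)c3C(=O)O)cc(=O)c12 | target

**Totals**
Total step count: 4. Longest linear sequence: 4 (1 → 6 → 9 → 11 → 12).

**Steps most likely to fail, with fallbacks**

Step 3 (the new step). The enolate of 9 may simply persist, or the exchange may stall at an equilibrium. The fallback uses known chemistry, sets out from 9 and comes back at 11. LiOH (4 equiv) in THF–H2O at 0 °C to rt opens the enol lactone to 2-[4-(2,4-dihydroxy-6-heptylphenyl)-2,4-dioxobutyl]-3,4,6-trimethoxybenzoic acid F5. Its carboxylate cannot undergo Dieckmann closure. After cold acidification, the classical acid-catalysed cyclodehydration of a 2-hydroxyaryl 1,3-diketone (catalytic H2SO4 in AcOH at rt, or TFA in CH2Cl2) closes the pyranone and gives 11.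

Step 2. Acid 8 may lose CO2 at 70 °C, or the lactone carbonyl may acylate 7. The fallback sets out from 8 and 7 and comes back at 9. The ester C–O bond is made first and the acyl group is moved afterwards. EDC·HCl, catalytic DMAP and 3 equiv of 7 in CH2Cl2 at 0 °C give 3-heptyl-5-hydroxyphenyl 2-(5,6,8-trimethoxy-1-oxo-1H-isochromen-3-yl)acetate F4. A Fries rearrangement (Sc(OTf)3 10 mol%, toluene–MeNO2, 80 °C, or 254 nm light) brings the acyl group to the ring carbon next to the heptyl chain, which is 9.

Step 1. Transmetalation of the di-ortho-substituted arylzinc may be slow, or coupling may occur at the wrong allyl terminus. The fallback sets out from 1 and comes back at 8.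
- The same dilithio species 3 is quenched with MeI to give 2,4,5-trimethoxy-6-methylbenzoic acid F1.
- LiN(i-Pr)2 (3.3 equiv) in THF at –78 °C makes the benzylic (toluate) dianion. This is acylated with ethyl 3,3-diethoxyacrylate and treated with cold dilute HCl to give 6-(4-ethoxy-2,4-dioxobutyl)-2,4,5-trimethoxybenzoic acid F2.
- TFAA/TFA closes the enol lactone to ethyl 2-(5,6,8-trimethoxy-1-oxo-1H-isochromen-3-yl)acetate F3.
- Aqueous HCl in AcOH at 60 °C cleaves the ethyl ester to give 8.

**Further compounds**
F1 | step 1 | 2,4,5-trimethoxy-6-methylbenzoic acid | Cc1c(OC)c(OC)cc(OC)c1C(=O)O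
F2 | step 1 | 6-(4-ethoxy-2,4-dioxobutyl)-2,4,5-trimethoxybenzoic acid | CCOC(=O)CC(=O)Cc1c(OC)c(OC)cc(OC)c1C(=O)O
F3 | step 1 | ethyl 2-(5,6,8-trimethoxy-1-oxo-1H-isochromen-3-yl)acetate | CCOC(=O)CC1=Cc2c(OC)c(OC)cc(OC)c2C(=O)O1
F4 | step 2 | 3-heptyl-5-hydroxyphenyl 2-(5,6,8-trimethoxy-1-oxo-1H-isochromen-3-yl)acetate | CCCCCCCc1cc(O)cc(OC(=O)CC2=Cc3c(OC)c(OC)cc(OC)c3C(=O)O2)c1
F5 | step 3 | 2-[4-(2,4-dihydroxy-6-heptylphenyl)-2,4-dioxobutyl]-3,4,6-trimethoxybenzoic acid | CCCCCCCc1cc(O)cc(O)c1C(=O)CC(=O)Cc1c(OC)c(OC)cc(OC)c1C(=O)O
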